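**Conventions and assumptions.** Eremophilane numbering is used for every decalin: ring A = C1–C5 and C10, ring B = C5–C10, C14 = methyl on C5, C15 = methyl on C4, C11–C13 = the three-carbon group on C7. β is the face that carries C14. Assumption: 3, 15, 25 and 29 are purchased, and the antipode of 5 collected in step 2 is identified as (1S,4S,7S) by crystallographic or chiroptical correlation.

Compound numbers used throughout: 1 creosol; 2 PhI(OAc)2; 3 ethyl vinyl ketone; 4 masked o-benzoquinone; 5 racemic adduct; 6 resolved adduct; 7 lithium enolate; 8 enol silane; 9 cis-decalin; 10 mono-methoxy enone; 11 enone; 12 dienolate; 13 sulfilimine; 14 dienone; 15 acetone; 16 enolate; 17 ketol; 18 keto ketol; 19 chlorosulfite; 20 diketone; 21 dilithium species; 22 bis-silyl compound; 23 enolate; 24 hydroxy ketone; 25 (E)-3-methylpent-2-enoic acid; 26 mixed anhydride; 27 silyl ether ester; 28 hydroxy ester; 29 angelic acid; 30 mixed anhydride; 31 target.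

## Analysis of the target

The target 31, (3R,4R,5R,7S,9S,10R)-3-angeloyloxy-9-[(E)-3-methylpent-2-enoyloxy]eremophil-11-en-8-one, is a trans-fused decalin with six stereocentres, five of them contiguous along C3–C4–C5–C10–C9 and the sixth, C7, across the C8 carbonyl. The quaternary C5 carries an axial β-methyl; every other substituent is equatorial in the chair–chair form: the C4 methyl (β, cis to C14), the C3 oxygen (α), the C7 isopropenyl group (α) and the C9 oxygen (α), with H10 α and anti to C14. C3, C7, C9 and C10 therefore hold the thermodynamically preferred configuration once the trans-decalin exists, whereas the vicinal C4/C5 pair has to come from a stereospecific C–C bond formation. The sensitive groups are the angelate (Z to E isomerisation), the β,γ-unsaturated ketone (the C7 isopropenyl group can slip into conjugation with C8), the α-acyloxy ketone at C8/C9, and two different unsaturated esters on two secondary alcohols. The synthesis is hard because of the quaternary C5 next to C4, because hydride must reach C3 from the face that C14 shields, and because both α-positions of the C8 ketone must be functionalised differently (carbon at C7, oxygen at C9). The plan rests on one feature: ring B with its C5 methyl, C8 carbonyl and C9 oxygen is a dearomatised 2-methoxy-4-methylphenol (1), and C1–C4 with C15 is the vinyl ketone 3. The two are joined at C1–C10 and C2–C7 by cycloaddition, and the C2–C7 bond is then exchanged for C4–C5 by a sigmatropic shift.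

## Retrosynthetic reasoning

**Ester bonds.** The two acyl–oxygen bonds are cut first, the angelate last in the forward sense because it isomerises most easily: 31 goes back to hydroxy ester 28 and acid 29, and 28 to hydroxy ketone 24 and acid 25. The two secondary alcohols must never be free at the same time, so 24 carries a silyl ether at C3 while C9 is acylated.

**C9–O bond.** The C9 oxygen is removed to give the C8–C9 enolate 23, stored as the bis-silyl compound 22. The cut is made here because a trans-fused C8 ketone enolises by preference towards C7, so the C9 enolate must come from a reaction that can only produce it. The forward step is an enolate hydroxylation from the face opposite C14.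

**C10–H and C3–H bonds.** 22 is traced to the enone-ketone 20 by adding back the C9=C10 double bond and the C3 carbonyl. One dissolving-metal reduction should do three things: set H10 trans to C14, produce the C8–C9 enolate regiospecifically, and reduce C3 under thermodynamic control to the equatorial alcohol, which kinetic hydride delivery would not give.

**Isopropenyl group and C7–C11 bond.** 20 goes back through keto ketol 18 and ketol 17 to dienone 14 and acetone 15. The C7–C11 bond is cut because conjugate reduction of the less substituted double bond of 14 creates the C7 enolate unambiguously. The forward aldol has to place the substituent anti to C14.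

**C9=C10 unsaturation and the methoxy groups.** 14 comes from enone 11 by dehydrogenation at the only enolisable position, C9, and 11 from the ketal 9 by reductive removal of both methoxy groups. The C9 oxygen is deliberately given up: the C9=C10 alkene is the only handle for correcting the cis ring fusion, and the oxygen is put back later.

**C4–C5 bond (key disconnection).** 9 is reconnected to the bicyclic enol silane 8 by breaking C4–C5 and re-forming the C2–C7 bridge bond. This converts the hardest element, the tertiary–quaternary C4/C5 pair and ring A, into the geometry of an enol ether and the chirality of a rigid bicycle. The forward [3,3] shift must transfer both faithfully.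

**Enol silane, resolution and cycloaddition.** 8 is the E enol silane of ketone 6, obtained by resolution of racemate 5. Cutting C1–C10 and C2–C7 of 5 gives dienone 4 and vinyl ketone 3, and 4 is the oxidation product of phenol 1 with oxidant 2. The forward cycloaddition has to be ortho- and endo-selective so that the side chain lies under the C5=C6 bridge.

## Alternatives that were turned down

**Alternative 1:** The C7–C8 bond of ring B is cut, leading to aldehyde A2, a ring-A cyclohexane with a prenyl group on C5 and an acyloxy-acetaldehyde arm on C10. In the forward step a Lewis acid promotes an intramolecular carbonyl-ene reaction through C7 with transfer of a methyl hydrogen, giving A1 with the 7α-isopropenyl and 8β-hydroxyl groups, in the manner of the classical ene closure to a trans-2-isopropenylcyclohexanol.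
- For: the isopropenyl group is formed regiospecifically, the ring fusion is already trans in A2, and the C9 ester and C3 oxygen are in place. On the isopropenyl group this alternative is stronger than the chosen route, which depends on a kinetic dehydration.
- Against: C3, C4, C5, C9 and C10 must all be set before the key step on a flexible monocycle, so the C4/C5 problem is not addressed by the key step. A2 is an α-acyloxy aldehyde with an epimerisable C9 that is prone to acyl shift, and A1 still needs oxidation at C8 between two epimerisable centres.
- Comparison: the chosen strategy spends more steps after its key step, but it makes ring A and the C4/C5 pair in one stereospecific operation from two commodity building blocks.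

**Alternative 2:** Two bonds are cut, C9–C10 and C4–C5, which opens both rings to the acyclic aldehyde A4 with an E trisubstituted C5=C10 alkene, a silyl enol ether terminator and a C8 ether. In the forward step a Lewis acid activates the C9 aldehyde, C10 attacks it, and the tertiary C5 cation is captured by C4 to give A3.
- For: the trans ring fusion and four stereocentres (C4, C5, C9, C10) arise directly from a chair–chair array. On the ring fusion this alternative is clearly stronger than the chosen route, which delivers a cis-decalin and must pass through a C9=C10 enone.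
- Against: the facial course of the initiation and the C9 carbinol configuration rest on a single α-alkoxy stereocentre in a flexible chain. The tertiary cation can lose a proton, and the benzylic ether is labile to the Lewis acid. The C7 substituent is absent and must later be introduced next to C8 with a C7/C9 regiochemical problem, and the C3 ketone poses the same reduction problem.
- Comparison: the core is reached in fewer steps on paper, but the stereochemistry depends on conformational preference. In the chosen route a rigid bicycle enforces it and the order of bond formation is fixed.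

**Alternative 3:** The C1–C10 bond is cut, leading to A6, a 4-methylcyclohexa-2,5-dienone whose C5 bears a side chain with the C3 and C4 stereocentres and a Z alkenyl iodide. In the forward step zerovalent palladium inserts into the C1–I bond, the alkenyl group adds to C10 of one of the two dienone double bonds, and the palladium enolate is reduced by a formate source to give A5.
- For: the key step is catalytic, and the C3 oxygen already has its α-configuration. On C3 this alternative is stronger than the chosen route, which needs a thermodynamically controlled reduction.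
- Against: the C4–C5 bond must be formed intermolecularly when A6 is built, which is the least dependable place for it. The choice between the two dienone arms decides the C5/C10 relationship and depends on the side-chain conformation. A5 is again cis-fused, lacks the C9 oxygen and the C7 substituent, and carries a C1=C2 alkene that must be reduced selectively.
- Comparison: the chosen strategy needs the same later ring-B operations but forms C4–C5 intramolecularly and stereospecifically.

Key step: step 4

## Route

Step 1
Reactants: 1 creosol (2-methoxy-4-methylphenol); 2 (diacetoxyiodo)benzene PhI(OAc)2; 3 ethyl vinyl ketone (pent-1-en-3-one)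
Product: 5 racemic endo adduct rac-(1S*,4S*,7S*)-3,3-dimethoxy-5-methyl-7-propanoylbicyclo[2.2.2]oct-5-en-2-one, via masked o-benzoquinone 4 (not isolated)
Conditions: PhI(OAc)2 (1.1 equiv), 3 (10 equiv), MeOH, 0 °C → rt, slow addition of 1
Reagents that add atoms: methanol, CO
Why: Oxidative dearomatisation: the phenol is oxidised and methanol is captured at the methoxy-bearing carbon to give dienone 4, which is trapped in situ by excess 3 in a Diels–Alder reaction faster than it dimerises. The acyl-bearing carbon of 3 bonds to the dienone α-carbon (ortho orientation, reinforced by the diene methyl) and the acyl group lies endo under the new C5=C6 bridge, so the three stereocentres form in one relative configuration.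

Step 2
Reactants: 5
Product: 6 (1S,4S,7S)-3,3-dimethoxy-5-methyl-7-propanoylbicyclo[2.2.2]oct-5-en-2-one
Conditions: preparative HPLC, amylose tris(3,5-dimethylphenylcarbamate) stationary phase, hexane/i-PrOH, rt
Reagents that add atoms: none
Why: No dependable catalytic enantioselective version of this cycloaddition exists, so the racemate is separated physically on a polysaccharide carbamate phase, a general method for neutral ketones. The (1S,4S,7S) antipode is the one whose bridgehead configuration leads to 5R in 31.

Step 3
Reactants: 6
Product: 8 (1S,4S,7S)-7-[(1E)-1-(tert-butyldimethylsilyloxy)prop-1-en-1-yl]-3,3-dimethoxy-5-methylbicyclo[2.2.2]oct-5-en-2-one, via lithium E-enolate 7 (not isolated)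
Conditions: LiN(SiMe3)2, Et3N, PhMe, −78 °C; then TBSOTf, −78 → 0 °C
Reagents that add atoms: tert-butyldimethylsilyl trifluoromethanesulfonate, CC(C)(C)[Si](C)(C)OS(=O)(=O)C(F)(F)F
Why: Kinetic enolisation and O-silylation: the ring ketone has no removable α-hydrogen (bridgehead and ketal carbon), and the hindered amide removes a proton from the ethyl CH2, not from the tertiary C2. Amine-solvated lithium hexamethyldisilazide in a hydrocarbon is expected to give the enolate with methyl anti to oxygen for α-branched ethyl ketones, and silylation at low temperature fixes this E geometry.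

Step 4
Reactants: 8
Product: 9 cis-fused 3-(tert-butyldimethylsilyloxy)-9,9-dimethoxy-4β,5β-dimethyldecalin-2,6-dien-8-one (10β-H)
Conditions: degassed PhMe (0.02 M), Et3N (5 mol%), sealed base-washed tube, 200 °C
Reagents that add atoms: none
Why: Heating should bring about a concerted, suprafacial [3,3]-sigmatropic shift of the 1,5-diene C4=C3–C2–C7–C6=C5; the closest known reaction type is the Cope rearrangement of endo-alkenyl bicyclo[2.2.2]oct-5-en-2-ones derived from masked o-benzoquinones, which gives cis-decalins. C4 bonds to C5 while the C2–C7 bridge bond breaks, so ring A closes as a six-membered ring through the six-atom pericyclic array, which the bicycle holds in a boat because a chair would need C3 where C1 already sits. C5 becomes stereogenic under control of the C10 bridgehead: the enol ether can only reach the face of C5=C6 that is syn to the C1–C2 bridge, so C14 ends cis to H10 and the absolute configuration of 8 is transferred. C4 is controlled by the enol-ether geometry: in the boat the C4 substituent that is cis to C2 eclipses C10 and ends cis to C14, so the E isomer gives the 4β,5β-dimethyl pair. The step needs the endo side chain (step 1), the E geometry (step 3) and a rate advantage over cycloreversion. That advantage should come from the radical-stabilising silyloxy group at C3 and acyl group at C7, from release of bicyclic strain and from the new conjugated C6=C7–C8 enone, which also make the shift irreversible.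

Step 5
Reactants: 9
Product: 11 cis-fused 3-(tert-butyldimethylsilyloxy)-4β,5β-dimethyldecalin-2,6-dien-8-one (10β-H), via 9-methoxy enone 10 (not isolated)
Conditions: SmI2 (4.4 equiv), THF–MeOH (4:1), −78 °C
Reagents that add atoms: none
Why: Reductive cleavage of an α-alkoxy ketone: electron transfer to the C8 carbonyl expels each methoxy group in turn and the samarium enolate is protonated at C9 by methanol. This should be much faster at −78 °C than reduction of the enone itself, and the enol silane is not a substrate.

Step 6
Reactants: 11
Product: 14 3-(tert-butyldimethylsilyloxy)-4β,5β-dimethyldecalin-2,6,9-trien-8-one, via lithium dienolate 12 (not isolated), via C9 sulfilimine 13 (not isolated)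
Conditions: LiN(i-Pr)2, THF, −78 °C; then PhS(Cl)=N-t-Bu, −78 °C
Reagents that add atoms: none
Why: C9 is the only acidic position of 11 (C7 is vinylic, C5 quaternary), so the amide gives the cross-conjugated dienolate. Sulfinimidoylation at C9 from the convex β-face, cis to H10, is followed by syn-elimination across C9–C10 (one-pot dehydrogenation of a lithium enolate), a method chosen because it acts on the enolate and leaves the silyl enol ether alone. The C10 stereocentre is removed on purpose.

Step 7
Reactants: 14; 15 acetone
Product: 17 7α-(2-hydroxypropan-2-yl)-3-(tert-butyldimethylsilyloxy)-4β,5β-dimethyldecalin-2,9-dien-8-one, via lithium enolate 16 (not isolated)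
Conditions: LiBH(s-Bu)3, THF, −78 °C; then ZnCl2, 15, −78 → −40 °C; aq. NH4Cl
Reagents that add atoms: none
Why: Conjugate reduction–aldol: the bulky hydride adds to the unsubstituted β-carbon C6 and not to the fully substituted C10, which creates the C7 enolate regiospecifically; after transmetalation to zinc it adds to acetone. Acetone approaches C7 anti to the pseudo-axial C14, and the 7α (pseudo-equatorial) ketol is also the thermodynamic product of this reversible addition.

Step 8
Reactants: 17
Product: 18 7α-(2-hydroxypropan-2-yl)-4β,5β-dimethyldecal-9-ene-3,8-dione
Conditions: HF·pyridine, pyridine, THF, 0 °C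
Reagents that add atoms: none
Why: Fluoride-assisted protodesilylation of the enol silane (protonation at C2) frees the C3 ketone under buffered conditions that spare the tertiary β-ketol and the enone. C4 is not involved and keeps its configuration.

Step 9
Reactants: 18
Product: 20 (4R,5R,7S)-eremophila-9,11-diene-3,8-dione (7α-isopropenyl-4β,5β-dimethyldecal-9-ene-3,8-dione), via chlorosulfite 19 (not isolated)
Conditions: SOCl2, pyridine, CH2Cl2, −30 → 0 °C
Reagents that add atoms: none
Why: E2 dehydration of a tertiary chlorosulfite by pyridine: six accessible methyl hydrogens are favoured statistically and sterically over the single hindered tertiary H7, so the kinetic product should be the isopropenyl isomer, with the conjugated isopropylidene ketone as a separable minor product. Low temperature and the absence of strong base keep the β,γ-unsaturated ketone from isomerising.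

Step 10
Reactants: 20
Product: 22 3α,8-bis(trimethylsilyloxy)eremophila-8,11-diene (10α-H and trans ring fusion), via dilithium alkoxide enolate 21 (not isolated)
Conditions: Li, NH3(l)/THF, t-BuOH, −78 → −33 °C; isoprene; then Me3SiCl, Et3N, THF, −78 → 0 °C
Reagents that add atoms: chlorotrimethylsilane, C[Si](C)(C)Cl
Why: Dissolving-metal reduction: the enone takes up two electrons and is protonated axially at C10 on the α-face (trans-decalin), leaving the C8–C9 enolate, which as an enolate is protected from further reduction. The isolated C3 ketone is reduced through its ketyl to the more stable equatorial 3α-alkoxide, since the axial epimer would clash 1,3-diaxially with C14. Silylation of both oxygens stores the regiodefined enolate as an enol silane and protects the C3 alcohol.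

Step 11
Reactants: 22
Product: 24 9α-hydroxy-3α-(trimethylsilyloxy)eremophil-11-en-8-one, via lithium enolate 23 (not isolated)
Conditions: MeLi, THF, 0 °C; then (camphorsulfonyl)oxaziridine, −78 °C; aq. NH4Cl
Reagents that add atoms: (10-camphorsulfonyl)oxaziridine (either antipode), CC1(C)C2CCC13CS(=O)(=O)N4OC34C2
Why: MeLi cleaves only the enol silyl ether and regenerates the C8–C9 lithium enolate without equilibration, and the N-sulfonyloxaziridine transfers oxygen to C9 (enolate α-hydroxylation). Attack on the α-face, anti to the axial C14, gives the equatorial 9α-alcohol, which is also the thermodynamically preferred epimer; the isopropenyl alkene is inert to this oxidant.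

Step 12
Reactants: 24; 25 (E)-3-methylpent-2-enoic acid
Product: 28 3α-hydroxy-9α-[(E)-3-methylpent-2-enoyloxy]eremophil-11-en-8-one, via mixed anhydride 26 (not isolated), via silyl ether ester 27 (not isolated)
Conditions: 25, 2,4,6-Cl3C6H2COCl, Et3N, THF, rt; then 24, DMAP, PhMe, rt; then citric acid, MeOH, 0 °C
Reagents that add atoms: none
Why: Yamaguchi esterification: the mixed anhydride acylates the only free hydroxyl, the C9 α-ketol, under mildly basic conditions that the C3 silyl ether survives. Brief acidic methanolysis then removes the trimethylsilyl group without touching the ester or the alkene.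

Step 13
Reactants: 28; 29 angelic acid ((Z)-2-methylbut-2-enoic acid)
Product: 31 (3R,4R,5R,7S,9S,10R)-3-angeloyloxy-9-[(E)-3-methylpent-2-enoyloxy]eremophil-11-en-8-one, via mixed anhydride 30 (not isolated)
Conditions: 29, 2,4,6-Cl3C6H2COCl, Et3N, PhMe, rt; then 28, 75 °C
Reagents that add atoms: none
Why: Mixed-anhydride esterification without a nucleophilic catalyst is the established way to attach angelic acid without Z to E isomerisation. The equatorial 3α-alcohol is the only hydroxyl left, so no selectivity question arises.

## Compound list

1 | creosol (2-methoxy-4-methylphenol) | COc1cc(C)ccc1O | starting material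
2 | (diacetoxyiodo)benzene, PhI(OAc)2 | CC(=O)OI(OC(C)=O)c1ccccc1 | starting material
3 | ethyl vinyl ketone (pent-1-en-3-one) | CCC(=O)C=C | starting material
4 | 6,6-dimethoxy-4-methylcyclohexa-2,4-dien-1-one (masked o-benzoquinone, not isolated) | COC1(OC)C=C(C)C=CC1=O | intermediate
5 | racemic endo adduct, rac-(1S*,4S*,7S*)-3,3-dimethoxy-5-methyl-7-propanoylbicyclo[2.2.2]oct-5-en-2-one (both antipodes) | CC1=C[C@@H]2C(=O)C(OC)(OC)[C@H]1C[C@@H]2C(=O)CC.CC1=C[C@H]2C(=O)C(OC)(OC)[C@@H]1C[C@H]2C(=O)CC | intermediate
6 | (1S,4S,7S)-3,3-dimethoxy-5-methyl-7-propanoylbicyclo[2.2.2]oct-5-en-2-one | CC1=C[C@@H]2C(=O)C(OC)(OC)[C@H]1C[C@@H]2C(=O)CC | intermediate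
7 | lithium E-enolate of 6 (methyl anti to oxygen, not isolated) | CC1=C[C@@H]2C(=O)C(OC)(OC)[C@H]1C[C@@H]2/C(O[Li])=C\C | intermediate
8 | (1S,4S,7S)-7-[(1E)-1-(tert-butyldimethylsilyloxy)prop-1-en-1-yl]-3,3-dimethoxy-5-methylbicyclo[2.2.2]oct-5-en-2-one | CC1=C[C@@H]2C(=O)C(OC)(OC)[C@H]1C[C@@H]2/C(O[Si](C)(C)C(C)(C)C)=C\C | intermediate
9 | cis-fused 3-(tert-butyldimethylsilyloxy)-9,9-dimethoxy-4β,5β-dimethyldecalin-2,6-dien-8-one (10β-H) | C1=C[C@]2(C)[C@@H](C)C(O[Si](C)(C)C(C)(C)C)=CC[C@@H]2C(OC)(OC)C1=O | intermediate
10 | cis-fused 3-(tert-butyldimethylsilyloxy)-9-methoxy-4β,5β-dimethyldecalin-2,6-dien-8-one (both C9 epimers, not isolated) | C1=C[C@]2(C)[C@@H](C)C(O[Si](C)(C)C(C)(C)C)=CC[C@@H]2C(OC)C1=O | intermediate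
11 | cis-fused 3-(tert-butyldimethylsilyloxy)-4β,5β-dimethyldecalin-2,6-dien-8-one (10β-H) | C1=C[C@]2(C)[C@@H](C)C(O[Si](C)(C)C(C)(C)C)=CC[C@@H]2CC1=O | intermediate
12 | lithium 6,8-dienolate of 11 (not isolated) | C1=C[C@]2(C)[C@@H](C)C(O[Si](C)(C)C(C)(C)C)=CC[C@@H]2C=C1O[Li] | intermediate
13 | 9β-(N-tert-butyl-S-phenylsulfinimidoyl) derivative of 11 (not isolated) | C1=C[C@]2(C)[C@@H](C)C(O[Si](C)(C)C(C)(C)C)=CC[C@@H]2[C@@H](S(=NC(C)(C)C)c3ccccc3)C1=O | intermediate
14 | 3-(tert-butyldimethylsilyloxy)-4β,5β-dimethyldecalin-2,6,9-trien-8-one | C1=C[C@]2(C)[C@@H](C)C(O[Si](C)(C)C(C)(C)C)=CCC2=CC1=O | intermediate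
15 | acetone | CC(C)=O | starting material
16 | lithium 7,9-dienolate from conjugate reduction of 14 (not isolated) | C=1C[C@]2(C)[C@@H](C)C(O[Si](C)(C)C(C)(C)C)=CCC2=CC=1O[Li] | intermediate
17 | 7α-(2-hydroxypropan-2-yl)-3-(tert-butyldimethylsilyloxy)-4β,5β-dimethyldecalin-2,9-dien-8-one | CC(C)(O)[C@@H]1C[C@]2(C)[C@@H](C)C(O[Si](C)(C)C(C)(C)C)=CCC2=CC1=O | intermediate
18 | 7α-(2-hydroxypropan-2-yl)-4β,5β-dimethyldecal-9-ene-3,8-dione | CC(C)(O)[C@@H]1C[C@]2(C)[C@@H](C)C(=O)CCC2=CC1=O | intermediate
19 | chlorosulfite ester of 18 (not isolated) | CC(C)(OS(=O)Cl)[C@@H]1C[C@]2(C)[C@@H](C)C(=O)CCC2=CC1=O | intermediate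
20 | (4R,5R,7S)-eremophila-9,11-diene-3,8-dione | C=C(C)[C@@H]1C[C@]2(C)[C@@H](C)C(=O)CCC2=CC1=O | intermediate
21 | dilithium 3α-alkoxide 8-enolate (10α-H, not isolated) | C=C(C)[C@@H]1C[C@]2(C)[C@@H](C)[C@H](O[Li])CC[C@H]2C=C1O[Li] | intermediate
22 | 3α,8-bis(trimethylsilyloxy)eremophila-8,11-diene (10α-H) | C=C(C)[C@@H]1C[C@]2(C)[C@@H](C)[C@H](O[Si](C)(C)C)CC[C@H]2C=C1O[Si](C)(C)C | intermediate
23 | lithium 8-enolate of the 3α-trimethylsilyl ether (not isolated) | C=C(C)[C@@H]1C[C@]2(C)[C@@H](C)[C@H](O[Si](C)(C)C)CC[C@H]2C=C1O[Li] | intermediate
24 | 9α-hydroxy-3α-(trimethylsilyloxy)eremophil-11-en-8-one | C=C(C)[C@@H]1C[C@]2(C)[C@@H](C)[C@H](O[Si](C)(C)C)CC[C@H]2[C@H](O)C1=O | intermediate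
25 | (E)-3-methylpent-2-enoic acid | CC/C(C)=C/C(=O)O | starting material
26 | (E)-3-methylpent-2-enoic 2,4,6-trichlorobenzoic anhydride (not isolated) | CC/C(C)=C/C(=O)OC(=O)c1c(Cl)cc(Cl)cc1Cl | intermediate
27 | 9α-[(E)-3-methylpent-2-enoyloxy]-3α-(trimethylsilyloxy)eremophil-11-en-8-one (not isolated) | C=C(C)[C@@H]1C[C@]2(C)[C@@H](C)[C@H](O[Si](C)(C)C)CC[C@H]2[C@H](OC(=O)/C=C(\C)CC)C1=O | intermediate
28 | 3α-hydroxy-9α-[(E)-3-methylpent-2-enoyloxy]eremophil-11-en-8-one | C=C(C)[C@@H]1C[C@]2(C)[C@@H](C)[C@H](O)CC[C@H]2[C@H](OC(=O)/C=C(\C)CC)C1=O | intermediate
29 | angelic acid ((Z)-2-methylbut-2-enoic acid) | C/C=C(/C)C(=O)O | starting material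
30 | angelic 2,4,6-trichlorobenzoic anhydride (not isolated) | C/C=C(/C)C(=O)OC(=O)c1c(Cl)cc(Cl)cc1Cl | intermediate
31 | (3R,4R,5R,7S,9S,10R)-3-angeloyloxy-9-[(E)-3-methylpent-2-enoyloxy]eremophil-11-en-8-one | C=C(C)[C@@H]1C[C@]2(C)[C@@H](C)[C@H](OC(=O)/C(C)=C\C)CC[C@H]2[C@H](OC(=O)/C=C(\C)CC)C1=O | target

## Step count and least certain steps

Total step count: 13. Longest linear sequence: 13 steps, from 1 to 31; 3, 15, 25 and 29 enter as purchased reagents.

**Step 4 (key step).** The most likely failure is thermal cycloreversion of 8 to dienone 4 and the silyloxydiene competing with the sigmatropic shift. Recombination of the fragments would return racemic adduct and so erode enantiomeric purity, and dimerisation of the dienone would consume material. The fallback makes enantiopurity independent of the thermal step by deferring the resolution. It sets out from racemate 5, which is silylated under the conditions of step 3 to the racemic enol silane F1. F1 is rearranged to the racemic cis-decalin F2, which is separated on the chiral stationary phase. The fallback comes back to the route at 9.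

**Step 10.** The two reductions may not finish together: the ring-B enolate can be protonated by the alcohol and the regenerated C8 ketone reduced further, or the C3 ketone can be enolised by the basic medium and escape reduction. The fallback separates the two events and replaces thermodynamic control at C3 by inversion. It sets out from 20:
- The saturated C3 ketone alone is reduced with NaBH4 in MeOH–CH2Cl2 at −78 °C; hydride arrives anti to C14 and gives the axial 3β-hydroxy enone F3.
- The enone of F3 is reduced with Li in NH3 with one equivalent of t-BuOH, and the enolate is oxidised in the same flask with the oxaziridine to the 3β,9α-dihydroxy ketone F4.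
- The equatorial C9 hydroxyl is esterified with 25 to the 3β-hydroxy 9-ester F5; the axial C3 hydroxyl, flanked by C15 and syn-axial to C14, should react much more slowly.
- A Mitsunobu reaction with 29 (PPh3, diisopropyl azodicarboxylate) attaches the angelate with inversion at C3.

The fallback comes back to the route at 31.

**Step 9.** Elimination may take place towards C7 (loss of the acidic H7), giving the conjugated isopropylidene ketone, or the isopropenyl group may isomerise into conjugation afterwards. The fallback introduces the alkene intact by cross-coupling. It sets out from 14: the enolate 16, made as in step 7, is transmetalated with ZnCl2 and coupled with 2-bromopropene under Pd2(dba)3/P(t-Bu)3 catalysis (α-alkenylation of a ketone enolate). After kinetic protonation this gives the 7α-isopropenyl enol silane F6, and cleavage of its enol silane with HF·pyridine as in step 8 brings the fallback back to the route at 20.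

**Step 7.** The hydride may attack the dienone carbonyl directly, or the borane-complexed enolate may be captured poorly by acetone, with retro-aldol on warming. The fallback separates reduction from C–C bond formation. It sets out from 14: conjugate reduction with [(Ph3P)CuH]6 in the presence of Me3SiCl gives the silyl dienol ether F7, MeLi releases the borane-free lithium enolate 16, and ZnCl2 with 15 then gives the ketol. The fallback comes back to the route at 17.

## Further compounds

F1 | step 4 | racemic 7-[(1E)-1-(tert-butyldimethylsilyloxy)prop-1-en-1-yl]-3,3-dimethoxy-5-methylbicyclo[2.2.2]oct-5-en-2-one (racemate of 8) | CC1=C[C@@H]2C(=O)C(OC)(OC)[C@H]1C[C@@H]2/C(O[Si](C)(C)C(C)(C)C)=C\C.CC1=C[C@H]2C(=O)C(OC)(OC)[C@@H]1C[C@H]2/C(O[Si](C)(C)C(C)(C)C)=C\C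
F2 | step 4 | racemic cis-fused 3-(tert-butyldimethylsilyloxy)-9,9-dimethoxy-4,5-dimethyldecalin-2,6-dien-8-one (racemate of 9) | C1=C[C@]2(C)[C@@H](C)C(O[Si](C)(C)C(C)(C)C)=CC[C@@H]2C(OC)(OC)C1=O.C1=C[C@@]2(C)[C@H](C)C(O[Si](C)(C)C(C)(C)C)=CC[C@H]2C(OC)(OC)C1=O
F3 | step 10 | 3β-hydroxyeremophila-9,11-dien-8-one (4β,5β-dimethyl, 7α-isopropenyl) | C=C(C)[C@@H]1C[C@]2(C)[C@@H](C)[C@@H](O)CCC2=CC1=O
F4 | step 10 | 3β,9α-dihydroxyeremophil-11-en-8-one (10α-H) | C=C(C)[C@@H]1C[C@]2(C)[C@@H](C)[C@@H](O)CC[C@H]2[C@H](O)C1=O
F5 | step 10 | 3β-hydroxy-9α-[(E)-3-methylpent-2-enoyloxy]eremophil-11-en-8-one | C=C(C)[C@@H]1C[C@]2(C)[C@@H](C)[C@@H](O)CC[C@H]2[C@H](OC(=O)/C=C(\C)CC)C1=O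
F6 | step 9 | 7α-isopropenyl-3-(tert-butyldimethylsilyloxy)-4β,5β-dimethyldecalin-2,9-dien-8-one | C=C(C)[C@@H]1C[C@]2(C)[C@@H](C)C(O[Si](C)(C)C(C)(C)C)=CCC2=CC1=O
F7 | step 7 | 3-(tert-butyldimethylsilyloxy)-8-(trimethylsilyloxy)-4β,5β-dimethyldecalin-2,7,9-triene | C=1C[C@]2(C)[C@@H](C)C(O[Si](C)(C)C(C)(C)C)=CCC2=CC=1O[Si](C)(C)C
A1 | alternative 1 | 8β-hydroxy-7α-isopropenyl-9α-[(E)-3-methylpent-2-enoyloxy]-3α-(tert-butyldimethylsilyloxy)-4β,5β-dimethyl-trans-decalin | C=C(C)[C@@H]1C[C@]2(C)[C@@H](C)[C@H](O[Si](C)(C)C(C)(C)C)CC[C@H]2[C@H](OC(=O)/C=C(\C)CC)[C@H]1O
A2 | alternative 1 | ring-A aldehyde with C5 prenyl group and C10 acyloxy-acetaldehyde arm (ene precursor) | CC(C)=CC[C@]1(C)[C@@H](C)[C@H](O[Si](C)(C)C(C)(C)C)CC[C@H]1[C@H](OC(=O)/C=C(\C)CC)C=O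
A3 | alternative 2 | 9α-hydroxy-8β-(4-methoxybenzyloxy)-4β,5β-dimethyl-trans-decalin-3-one | C1C[C@]2(C)[C@@H](C)C(=O)CC[C@H]2[C@H](O)[C@H]1OCc3ccc(OC)cc3
A4 | alternative 2 | acyclic aldehyde with E C5=C10 alkene, Z silyl enol ether and C8 4-methoxybenzyl ether (bicyclisation precursor) | O=C[C@@H](OCc1ccc(OC)cc1)CC/C(C)=C/CC/C(O[Si](C)(C)C(C)(C)C)=C/C
A5 | alternative 3 | cis-fused 3α-(tert-butyldimethylsilyloxy)-4β,5β-dimethyldecalin-1,6-dien-8-one (10β-H) | C1=C[C@]2(C)[C@@H](C)[C@H](O[Si](C)(C)C(C)(C)C)C=C[C@@H]2CC1=O
A6 | alternative 3 | 4-methyl-4-[(Z)-alkenyl iodide side chain]cyclohexa-2,5-dienone (reductive Heck precursor) | I/C=C\[C@@H](O[Si](C)(C)C(C)(C)C)[C@H](C)C1(C)C=CC(=O)C=C1
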